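**Plan**
1. Retrosynthesis: first cut the O9 epoxyangelate, the O8 acetate and the lactone bond O6–C12 (C12 is carried as a PMB-protected allylic alcohol). Then cut C2–C3, and last C9–C10, C4=C5 and C7–C11. C5–C9 is L-arabinose.
2. Enabling feature: C2–C3 is the doubly allylic CH2–CH2 bond of the cyclodeca-1(10),4-diene ring. C3 is the primary end of the allyl unit C3–C4=C5 (acceptor as η3-allylpalladium). C2 is the primary end of the allyl unit C2–C1=C10 (donor as sulfonyl-stabilised carbanion).
3. Forward: the chain is built on the arabinofuranose ring and its ends are tied through C3–O–C(=O)–C2 into a twelve-membered α-sulfonyl lactone. This ring is contracted to the ten-membered carbocycle by extrusion of CO2. The sulfonyl helper leaves in the next step and the γ-lactone ring is closed last.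
4. Stereochemistry: C6 and C8 come from L-arabinose, C7 from convex-face addition to the bicyclic 3-ulose, C9 from a Felkin–Anh addition, and the epoxide from a Sharpless epoxidation. Z-C1=C10 comes from trans-hydroalumination/iodination of but-2-yn-1-ol and E-C4=C5 from a stabilised ylide.

Key step: step 20

Remark (numbering): germacranolide numbering is used: C1=C10(C14), C2, C3, C4(C15)=C5, C6 (lactone oxygen), C7 (OH, C11), C8 (OAc), C9 (epoxyangelate), C11(=C13)–C12(=O). On is the oxygen on Cn.
Remark (abbreviations): PMB = 4-methoxybenzyl, TBS = tert-butyldimethylsilyl, TBDPS = tert-butyldiphenylsilyl.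
Remark (assumption): 14, 23 and 38 are expected as anomer mixtures, and 29 and 30 as mixtures at C2. These centres are drawn without configuration and none of them survives in the target.

Step 1
Reactants: 1 2,3-dibromoprop-1-ene; 2 4-methoxybenzyl alcohol
Product: 3 2-bromoallyl 4-methoxybenzyl ether
Conditions: NaH, THF, 0 °C to rt
Reagents that add atoms: none
Why: Williamson ether synthesis in which the alkoxide displaces only the allylic bromide, the vinylic bromide being inert to SN2.

Step 2
Reactants: 4 but-2-yn-1-ol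
Product: 6 (Z)-3-iodobut-2-en-1-ol, via cyclic vinylalanate 5 (not isolated)
Conditions: NaAlH2(OCH2CH2OMe)2, THF, 0 °C to rt; then I2, −78 °C
Reagents that add atoms: iodine, II
Why: Hydroxyl-directed trans-hydroalumination of a propargylic alcohol and iodinolysis with retention place iodine on the future C10 cis to the CH2OH group, which fixes the Z geometry of C1=C10.

Step 3
Reactants: 6 (Z)-3-iodobut-2-en-1-ol
Product: 8 (Z)-3-iodobut-2-en-1-yl phenyl sulfone, via allylic mesylate 7 (not isolated)
Conditions: MsCl, Et3N, CH2Cl2, −20 °C; then PhSO2Na, DMF, rt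
Reagents that add atoms: methanesulfonyl chloride, CS(=O)(=O)Cl (stays only in 7); sodium benzenesulfinate, [Na+].[O-]S(=O)c1ccccc1
Why: SN2 S-alkylation of a sulfinate by a primary allylic sulfonate, which leaves the iodoalkene and its geometry untouched.

Step 4
Reactants: 9 angelic acid
Product: 10 (Z)-2-methylbut-2-en-1-ol
Conditions: LiAlH4, Et2O, 0 °C
Reagents that add atoms: none
Why: Hydride reduction of the carboxylic acid, in which LiAlH4 does not touch the trisubstituted alkene, so the Z geometry is kept.

Step 5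
Reactants: 10 (Z)-2-methylbut-2-en-1-ol
Product: 11 [(2R,3S)-2,3-dimethyloxiran-2-yl]methanol
Conditions: Ti(OiPr)4 (10 mol %), D-(−)-diethyl tartrate (12 mol %), t-BuOOH, 4 Å molecular sieves, CH2Cl2, −20 °C
Reagents that add atoms: tert-butyl hydroperoxide, CC(C)(C)OO
Why: Sharpless asymmetric epoxidation, in which D-(−)-tartrate should deliver oxygen to the face opposite to the one known for Z-trisubstituted allylic alcohols with the L-(+)-ester, and the syn addition keeps CH2OH and the C3 methyl cis.

Step 6
Reactants: 11 [(2R,3S)-2,3-dimethyloxiran-2-yl]methanol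
Product: 12 (2S,3S)-2,3-dimethyloxirane-2-carboxylic acid
Conditions: RuCl3 (2 mol %), NaIO4, EtOAc/MeCN/H2O, rt
Reagents that add atoms: water, O; sodium periodate, [Na+].[O-]I(=O)(=O)=O
Why: Ruthenium tetroxide oxidation of a 2,3-epoxy alcohol to the glycidic acid, which leaves the epoxide and both stereocentres in place (the C2 descriptor changes only through the priority change).

Step 7
Reactants: 13 L-arabinose
Product: 15 5-O-TBDPS-1,2-O-isopropylidene-β-L-arabinofuranose, via 5-O-TBDPS-L-arabinofuranose 14 (not isolated)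
Conditions: TBDPSCl, pyridine, rt; then Me2C(OMe)2, TsOH (cat.), acetone, rt
Reagents that add atoms: tert-butyl(chloro)diphenylsilane, CC(C)(C)[Si](Cl)(c1ccccc1)c1ccccc1; 2,2-dimethoxypropane, COC(C)(C)OC
Why: Selective silylation of the primary hydroxyl traps the furanose form, and acid-catalysed acetalisation then bridges the only cis pair O1/O2, which leaves the hydroxyl on the future C7 as the single free one.

Step 8
Reactants: 15 5-O-TBDPS-1,2-O-isopropylidene-β-L-arabinofuranose
Product: 16 5-O-TBDPS-1,2-O-isopropylidene-β-L-threo-pentofuranos-3-ulose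
Conditions: Dess–Martin periodinane, CH2Cl2, rt
Reagents that add atoms: none
Why: Dess–Martin oxidation of the secondary alcohol under non-basic conditions, which avoids epimerisation at C8 and β-elimination.

Step 9
Reactants: 16 5-O-TBDPS-1,2-O-isopropylidene-β-L-threo-pentofuranos-3-ulose; 3 2-bromoallyl 4-methoxybenzyl ether
Product: 18 3-C-[3-(PMB-oxy)prop-1-en-2-yl]-5-O-TBDPS-1,2-O-isopropylidene-β-L-lyxofuranose, via vinyllithium 17 (not isolated)
Conditions: 3, t-BuLi (2 equiv), Et2O, −78 °C; then 16, −78 °C
Reagents that add atoms: none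
Why: Bromine–lithium exchange and 1,2-addition to the ketone, in which the acetonide and the CH2OSi arm both lie on the concave face of the cis-fused bicycle, so attack from the convex face sets C7 with its hydroxyl cis to O6.

Step 10
Reactants: 18 3-C-[3-(PMB-oxy)prop-1-en-2-yl]-5-O-TBDPS-1,2-O-isopropylidene-β-L-lyxofuranose
Product: 19 3-C-[3-(PMB-oxy)prop-1-en-2-yl]-1,2-O-isopropylidene-β-L-lyxofuranose
Conditions: Bu4NF, THF, 0 °C to rt
Reagents that add atoms: none
Why: Fluoride cleavage of the silyl ether, to which the acetal and the PMB ether are inert.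

Step 11
Reactants: 19 3-C-[3-(PMB-oxy)prop-1-en-2-yl]-1,2-O-isopropylidene-β-L-lyxofuranose
Product: 20 C9 aldehyde (the corresponding pentodialdo-1,4-furanose)
Conditions: Dess–Martin periodinane, CH2Cl2, 0 °C to rt
Reagents that add atoms: none
Why: Dess–Martin oxidation, in which only the primary alcohol can react because the C7 hydroxyl is tertiary.

Step 12
Reactants: 20 C9 aldehyde; 8 (Z)-3-iodobut-2-en-1-yl phenyl sulfone
Product: 21 C9 allylic alcohol (O9 anti to O8; Z-C1=C10; C2 bears SO2Ph)
Conditions: CrCl2 (6 equiv), NiCl2 (2 mol %), DMSO, rt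
Reagents that add atoms: none
Why: Nozaki–Hiyama–Kishi reaction, in which the alkenylchromium species forms with retention of the Z geometry, tolerates the sulfone and the free tertiary hydroxyl, and should add in the Felkin–Anh sense anti to the ring oxygen O8, giving the O8/O9-anti carbinol of the target.

Step 13
Reactants: 21 C9 allylic alcohol
Product: 22 O9-TBS ether of 21
Conditions: TBSOTf (1.1 equiv), 2,6-lutidine, CH2Cl2, −78 °C
Reagents that add atoms: tert-butyldimethylsilyl triflate, CC(C)(C)[Si](C)(C)OS(=O)(=O)C(F)(F)F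
Why: Silyl ether formation, in which the secondary allylic hydroxyl reacts at −78 °C while the hindered tertiary C7 hydroxyl stays free.

Step 14
Reactants: 22 O9-TBS ether of 21
Product: 23 O6/O7-isopropylidene lactol (free hemiacetal at C5)
Conditions: TsOH·H2O (10 mol %), acetone, rt
Reagents that add atoms: none
Why: Acid-catalysed acetal migration under thermodynamic control; as in lyxose and mannose, the 2,3-cis diol (O6/O7) holds the acetonide better than the O1/O2 pair, so the anomeric centre C5 is set free.

Step 15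
Reactants: 23 O6/O7-isopropylidene lactol; 24 ethyl 2-(triphenylphosphoranylidene)propanoate
Product: 25 open-chain (E)-enoate (C3 ester, free O8–H)
Conditions: toluene, 90 °C
Reagents that add atoms: none
Why: Wittig reaction of the lactol through its open aldehyde form, in which the stabilised α-methyl ylide gives the E-trisubstituted C4=C5 bond and the α-methyl group slows the oxa-Michael return of the freed O8–H.

Step 16
Reactants: 25 open-chain (E)-enoate
Product: 26 O8,O9-bis-TBS enoate
Conditions: TBSOTf (1.5 equiv), 2,6-lutidine, CH2Cl2, 0 °C to rt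
Reagents that add atoms: tert-butyldimethylsilyl triflate, CC(C)(C)[Si](C)(C)OS(=O)(=O)C(F)(F)F
Why: Silylation of the only free hydroxyl with the reactive triflate, which is needed because O8 stands next to the fully substituted C7.

Step 17
Reactants: 26 O8,O9-bis-TBS enoate
Product: 27 C3 allylic alcohol
Conditions: i-Bu2AlH (2.5 equiv), CH2Cl2, −78 °C
Reagents that add atoms: none
Why: 1,2-Reduction of an α,β-unsaturated ester to the allylic alcohol, to which sulfone, silyl ethers, acetal and PMB ether are inert.

Step 18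
Reactants: 27 C3 allylic alcohol
Product: 28 C3 imidazole-1-carboxylate
Conditions: 1,1'-carbonyldiimidazole, CH2Cl2, rt
Reagents that add atoms: 1,1'-carbonyldiimidazole, O=C(n1ccnc1)n1ccnc1
Why: Acylation of the primary alcohol by carbonyldiimidazole, which installs the one-carbon tether as an activated carbonic acid derivative.

Step 19
Reactants: 28 C3 imidazole-1-carboxylate
Product: 29 twelve-membered α-sulfonyl lactone (C3–O–C(=O)–C2)
Conditions: slow addition of 28 to LiN(SiMe3)2 (2.2 equiv), THF, −78 to −20 °C, 1 mM; AcOH quench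
Reagents that add atoms: none
Why: Intramolecular C-acylation of an α-sulfonyl carbanion (Dieckmann-type closure), made irreversible because the second equivalent of base turns the product into its stabilised enolate, while the low temperature holds back 1,4-elimination of the C9 silyloxy group.

Step 20
Reactants: 29 twelve-membered α-sulfonyl lactone
Product: 30 ten-membered (1(10)Z,4E)-diene bearing SO2Ph at C2
Conditions: Pd(PPh3)4 (10 mol %), toluene, 80 °C, 1 mM
Reagents that add atoms: none
Why: Proposed new method: zerovalent palladium should ionise the only allylic C–O bond that carries a leaving group, the primary C3–O bond of the lactone (O6 is an acetal oxygen and O9 a silyl ether), to a syn η3-allyl unit over C3–C4–C5 that stays tethered to the α-sulfonyl carboxylate. C2 then attacks the allyl terminus C3 anti to palladium, either as the sulfonyl- and carboxyl-stabilised carbanion formed by an internal proton shift from the acidic C2–H, followed by loss of CO2 from the resulting α-sulfonyl-β,γ-unsaturated acid at 80 °C, or after loss of CO2 as the sulfonyl-stabilised allyl anion; both orders end in 30 and the escape of CO2 makes the contraction irreversible. The closest known reaction type is the palladium-catalysed decarboxylative allylation of acyclic allyl α-sulfonyl carboxylates, together with decarboxylative ring contractions of cyclic allyl carbamates and allyl β-keto carboxylates, and what is new is the use on a macrolactone to reach a medium carbocycle. The O–C(=O) unit leaves the twelve-membered ring and the ten-membered ring closes at the unsubstituted terminus of the allyl unit (endo to C3–C5), whereas attack at C5 would give an eight-membered ring and would have to occur at a secondary carbon next to the fully substituted dioxolane. Donor and acceptor arise without external base inside one molecule, so 1 mM dilution should suffice against dimerisation; α-attack through C2 is secured because the γ-carbon C10 is fully substituted, the E geometry at C4=C5 is kept because the syn allyl complex is the stable one, and the Z geometry at C1=C10 is kept because this bond never binds to palladium. The only new stereocentre, C2, is not controlled and need not be, since it is erased in step 21.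

Step 21
Reactants: 30 ten-membered diene bearing SO2Ph at C2
Product: 31 protected germacra-1(10)Z,4E-diene (O6/O7 acetonide, O8 and O9 TBS, O12 PMB)
Conditions: PdCl2(dppp) (10 mol %), LiHBEt3 (3 equiv), THF, 0 °C
Reagents that add atoms: none
Why: Palladium-catalysed hydride substitution of an allylic sulfone, in which ionisation to the η3-allyl unit over C2–C1–C10 and hydride delivery to the less substituted terminus C2 remove the helper without shifting or isomerising C1=C10.

Step 22
Reactants: 31 protected germacra-1(10)Z,4E-diene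
Product: 32 O8,O9-diol
Conditions: Bu4NF, THF, rt to 40 °C
Reagents that add atoms: none
Why: Fluoride cleavage of both silyl ethers at a stage that holds no base-sensitive group.

Step 23
Reactants: 32 O8,O9-diol; 12 (2S,3S)-2,3-dimethyloxirane-2-carboxylic acid
Product: 34 O9 epoxyangelate (O8–H free), via mixed anhydride 33 (not isolated)
Conditions: 12, 2,4,6-trichlorobenzoyl chloride, Et3N, toluene, rt; then 32, DMAP, 0 °C to rt
Reagents that add atoms: 2,4,6-trichlorobenzoyl chloride, O=C(Cl)c1c(Cl)cc(Cl)cc1Cl (stays only in 33)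
Why: Yamaguchi esterification, which should select the allylic O9–H because O8–H is flanked by the fully substituted dioxolane carbon C7, and which leaves the stereocentres of the acid untouched.

Step 24
Reactants: 34 O9 epoxyangelate
Product: 35 O8 acetate
Conditions: Ac2O, DMAP (cat.), pyridine, CH2Cl2, rt
Reagents that add atoms: acetic anhydride, CC(=O)OC(C)=O
Why: DMAP-catalysed acetylation of the remaining secondary hydroxyl, no other free hydroxyl being present.

Step 25
Reactants: 35 O8 acetate
Product: 36 C12 allylic alcohol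
Conditions: DDQ, CH2Cl2/pH 7 buffer, 0 °C
Reagents that add atoms: none
Why: Oxidative cleavage of the PMB ether with DDQ under buffered conditions, which esters, epoxide, acetonide and trisubstituted alkenes tolerate.

Step 26
Reactants: 36 C12 allylic alcohol
Product: 37 triol (O6–H, O7–H, O12–H)
Conditions: AcOH/H2O (4:1), 35–40 °C
Reagents that add atoms: none
Why: Mild acid hydrolysis of the acetonide, chosen weak enough to spare the electron-poor glycidic ester and to avoid protonation of the ring alkenes and transannular cyclisation.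

Step 27
Reactants: 37 triol
Product: 39 target CNP0271187.2, via lactol 38 (not isolated)
Conditions: TEMPO (20 mol %), PhI(OAc)2 (2.5 equiv), CH2Cl2, rt
Reagents that add atoms: none
Why: TEMPO/PhI(OAc)2 oxidative lactonisation of a 2-methylene-1,4-diol, in which the primary allylic alcohol is oxidised first, the carbonyl is trapped by O6–H as the five-membered lactol (O8 is blocked as acetate and O7–H would give a four-membered ring) and the lactol is oxidised to the α-methylene-γ-lactone.

**Compound list**
1 | 2,3-dibromoprop-1-ene | C=C(Br)CBr | starting material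
2 | 4-methoxybenzyl alcohol | COc1ccc(CO)cc1 | starting material
3 | 2-bromoallyl 4-methoxybenzyl ether (C11–C13 unit) | C=C(Br)COCc1ccc(OC)cc1 | intermediate
4 | but-2-yn-1-ol | CC#CCO | starting material
5 | sodium cyclic vinylalanate (five-membered O–Al–C chelate) | CC1=CCO[Al-]1(OCCOC)OCCOC.[Na+] | intermediate
6 | (Z)-3-iodobut-2-en-1-ol | C/C(I)=C/CO | intermediate
7 | (Z)-3-iodobut-2-en-1-yl methanesulfonate | C/C(I)=C/COS(C)(=O)=O | intermediate
8 | (Z)-3-iodobut-2-en-1-yl phenyl sulfone (C2, C1, C10, C14) | C/C(I)=C/CS(=O)(=O)c1ccccc1 | intermediate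
9 | angelic acid, (Z)-2-methylbut-2-enoic acid | C/C=C(/C)C(=O)O | starting material
10 | (Z)-2-methylbut-2-en-1-ol | C/C=C(/C)CO | intermediate
11 | [(2R,3S)-2,3-dimethyloxiran-2-yl]methanol | OC[C@@]1(C)O[C@H]1C | intermediate
12 | (2S,3S)-2,3-dimethyloxirane-2-carboxylic acid (epoxyangelic acid) | OC(=O)[C@@]1(C)O[C@H]1C | intermediate
13 | L-arabinose (drawn in the aldehydo form) | O=C[C@H](O)[C@@H](O)[C@@H](O)CO | starting material
14 | 5-O-TBDPS-L-arabinofuranose (anomers) | OC1O[C@@H](CO[Si](c2ccccc2)(c2ccccc2)C(C)(C)C)[C@H](O)[C@H]1O | intermediate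
15 | 5-O-TBDPS-1,2-O-isopropylidene-β-L-arabinofuranose | CC1(C)O[C@H]2O[C@@H](CO[Si](c3ccccc3)(c3ccccc3)C(C)(C)C)[C@H](O)[C@H]2O1 | intermediate
16 | 5-O-TBDPS-1,2-O-isopropylidene-β-L-threo-pentofuranos-3-ulose | CC1(C)O[C@H]2O[C@@H](CO[Si](c3ccccc3)(c3ccccc3)C(C)(C)C)C(=O)[C@H]2O1 | intermediate
17 | 3-(PMB-oxy)prop-1-en-2-yllithium | [Li]C(=C)COCc1ccc(OC)cc1 | intermediate
18 | 3-C-[3-(PMB-oxy)prop-1-en-2-yl]-5-O-TBDPS-1,2-O-isopropylidene-β-L-lyxofuranose (C7 set) | CC1(C)O[C@H]2O[C@@H](CO[Si](c3ccccc3)(c3ccccc3)C(C)(C)C)[C@](O)(C(=C)COCc3ccc(OC)cc3)[C@H]2O1 | intermediate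
19 | 3-C-[3-(PMB-oxy)prop-1-en-2-yl]-1,2-O-isopropylidene-β-L-lyxofuranose | CC1(C)O[C@H]2O[C@@H](CO)[C@](O)(C(=C)COCc3ccc(OC)cc3)[C@H]2O1 | intermediate
20 | C9 aldehyde (pentodialdo-1,4-furanose of 19) | CC1(C)O[C@H]2O[C@@H](C=O)[C@](O)(C(=C)COCc3ccc(OC)cc3)[C@H]2O1 | intermediate
21 | C9 allylic alcohol, O9 anti to O8, Z-C1=C10, SO2Ph on C2 | CC1(C)O[C@H]2O[C@@H]([C@@H](O)/C(C)=C\CS(=O)(=O)c3ccccc3)[C@](O)(C(=C)COCc3ccc(OC)cc3)[C@H]2O1 | intermediate
22 | O9-TBS ether of 21 | CC1(C)O[C@H]2O[C@@H]([C@@H](O[Si](C)(C)C(C)(C)C)/C(C)=C\CS(=O)(=O)c3ccccc3)[C@](O)(C(=C)COCc3ccc(OC)cc3)[C@H]2O1 | intermediate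
23 | O6/O7-isopropylidene lactol (hemiacetal at C5, anomers) | OC1O[C@@H]([C@@H](O[Si](C)(C)C(C)(C)C)/C(C)=C\CS(=O)(=O)c2ccccc2)[C@@]2(C(=C)COCc3ccc(OC)cc3)OC(C)(C)O[C@@H]12 | intermediate
24 | ethyl 2-(triphenylphosphoranylidene)propanoate (C3, C4, C15) | CCOC(=O)C(C)=P(c1ccccc1)(c1ccccc1)c1ccccc1 | starting material
25 | open-chain (E)-enoate, O8–H free | CCOC(=O)/C(C)=C/[C@@H]1OC(C)(C)O[C@]1(C(=C)COCc2ccc(OC)cc2)[C@@H](O)[C@@H](O[Si](C)(C)C(C)(C)C)/C(C)=C\CS(=O)(=O)c2ccccc2 | intermediate
26 | O8,O9-bis-TBS enoate | CCOC(=O)/C(C)=C/[C@@H]1OC(C)(C)O[C@]1(C(=C)COCc2ccc(OC)cc2)[C@@H](O[Si](C)(C)C(C)(C)C)[C@@H](O[Si](C)(C)C(C)(C)C)/C(C)=C\CS(=O)(=O)c2ccccc2 | intermediate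
27 | C3 allylic alcohol | OC/C(C)=C/[C@@H]1OC(C)(C)O[C@]1(C(=C)COCc2ccc(OC)cc2)[C@@H](O[Si](C)(C)C(C)(C)C)[C@@H](O[Si](C)(C)C(C)(C)C)/C(C)=C\CS(=O)(=O)c2ccccc2 | intermediate
28 | C3 imidazole-1-carboxylate | O=C(OC/C(C)=C/[C@@H]1OC(C)(C)O[C@]1(C(=C)COCc2ccc(OC)cc2)[C@@H](O[Si](C)(C)C(C)(C)C)[C@@H](O[Si](C)(C)C(C)(C)C)/C(C)=C\CS(=O)(=O)c2ccccc2)n1ccnc1 | intermediate
29 | twelve-membered α-sulfonyl lactone (C2 epimers) | CC1(C)O[C@H]2/C=C(\C)COC(=O)C(S(=O)(=O)c3ccccc3)/C=C(/C)[C@H](O[Si](C)(C)C(C)(C)C)[C@H](O[Si](C)(C)C(C)(C)C)[C@@]2(C(=C)COCc3ccc(OC)cc3)O1 | intermediate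
30 | ten-membered (1(10)Z,4E)-diene with SO2Ph at C2 (C2 epimers) | CC1(C)O[C@H]2/C=C(\C)CC(S(=O)(=O)c3ccccc3)/C=C(/C)[C@H](O[Si](C)(C)C(C)(C)C)[C@H](O[Si](C)(C)C(C)(C)C)[C@@]2(C(=C)COCc3ccc(OC)cc3)O1 | intermediate
31 | protected germacra-1(10)Z,4E-diene | CC1(C)O[C@H]2/C=C(\C)CC/C=C(/C)[C@H](O[Si](C)(C)C(C)(C)C)[C@H](O[Si](C)(C)C(C)(C)C)[C@@]2(C(=C)COCc3ccc(OC)cc3)O1 | intermediate
32 | O8,O9-diol | CC1(C)O[C@H]2/C=C(\C)CC/C=C(/C)[C@H](O)[C@H](O)[C@@]2(C(=C)COCc3ccc(OC)cc3)O1 | intermediate
33 | mixed anhydride of 12 and 2,4,6-trichlorobenzoic acid | O=C(OC(=O)[C@@]1(C)O[C@H]1C)c1c(Cl)cc(Cl)cc1Cl | intermediate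
34 | O9 epoxyangelate, O8–H free | CC1(C)O[C@H]2/C=C(\C)CC/C=C(/C)[C@H](OC(=O)[C@@]3(C)O[C@H]3C)[C@H](O)[C@@]2(C(=C)COCc3ccc(OC)cc3)O1 | intermediate
35 | O8 acetate, O9 epoxyangelate | CC1(C)O[C@H]2/C=C(\C)CC/C=C(/C)[C@H](OC(=O)[C@@]3(C)O[C@H]3C)[C@H](OC(C)=O)[C@@]2(C(=C)COCc3ccc(OC)cc3)O1 | intermediate
36 | C12 allylic alcohol | CC1(C)O[C@H]2/C=C(\C)CC/C=C(/C)[C@H](OC(=O)[C@@]3(C)O[C@H]3C)[C@H](OC(C)=O)[C@@]2(C(=C)CO)O1 | intermediate
37 | triol (O6–H, O7–H, O12–H) | O[C@H]1/C=C(\C)CC/C=C(/C)[C@H](OC(=O)[C@@]2(C)O[C@H]2C)[C@H](OC(C)=O)[C@]1(O)C(=C)CO | intermediate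
38 | α-methylene lactol (anomers at C12) | C=C1C(O)O[C@H]2/C=C(\C)CC/C=C(/C)[C@H](OC(=O)[C@@]3(C)O[C@H]3C)[C@H](OC(C)=O)[C@]12O | intermediate
39 | CNP0271187.2 | C=C1C(=O)O[C@H]2/C=C(\C)CC/C=C(/C)[C@H](OC(=O)[C@@]3(C)O[C@H]3C)[C@H](OC(C)=O)[C@]12O | target

**Count and risks**
Total: 27 steps. Longest linear sequence: 21 steps (steps 7 to 27, from L-arabinose).

Step 20 (labelled step). After ionisation the open intermediate may be diverted into dimerisation, into loss of a β-hydrogen to a diene, or into simple protonation of the carbanion once CO2 has left, because closure has to pay the strain of the ten-membered ring. The fallback sets out from 27. The alcohol is turned into the allylic bromide F1 (MsCl, Et3N, then LiBr, THF). F1 is added slowly to LiN(SiMe3)2 in THF at −78 to 0 °C at high dilution, so the ring is closed by direct intramolecular SN2 alkylation of the sulfonyl carbanion. This is a known way to medium-ring terpenoid dienes that keeps both alkene geometries. The fallback comes back to the route at 30 and leaves out 28 and 29.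

Step 19. The carbanion may be consumed by intermolecular acylation, the amide base may attack the imidazole carboxylate, or the C9 silyloxy group may be lost by 1,4-elimination. The fallback sets out from 27. Double deprotonation with n-BuLi (2.1 equiv, THF, −78 °C) and trapping with CO2 gives, after careful acidification in the cold, the seco hydroxy acid F2. F2 is closed by Shiina macrolactonisation (2-methyl-6-nitrobenzoic anhydride, DMAP, CH2Cl2, high dilution), so the ring is made at the C–O bond instead of the C–C bond. The fallback comes back to the route at 29.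

Step 12. Facial selectivity at the aldehyde may be poor, since the ring oxygen and the free C7 hydroxyl can bind chromium and oppose the Felkin–Anh course. The fallback sets out from 21 as a mixture at C9. Dess–Martin oxidation gives the C9 enone F3. Reduction of F3 with Zn(BH4)2 in Et2O at −78 °C, with zinc held between the ketone oxygen and the ring oxygen O8, delivers hydride under chelation control to the O8/O9-anti alcohol. C9 is thus set by reduction of a ketone rather than by C–C bond formation. The fallback comes back to the route at 21.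

**Further compounds**
F1 | step 20 | C3 allylic bromide of 27 | BrC/C(C)=C/[C@@H]1OC(C)(C)O[C@]1(C(=C)COCc2ccc(OC)cc2)[C@@H](O[Si](C)(C)C(C)(C)C)[C@@H](O[Si](C)(C)C(C)(C)C)/C(C)=C\CS(=O)(=O)c2ccccc2
F2 | step 19 | seco hydroxy acid (CO2H and SO2Ph on C2, free C3–OH) | OC/C(C)=C/[C@@H]1OC(C)(C)O[C@]1(C(=C)COCc2ccc(OC)cc2)[C@@H](O[Si](C)(C)C(C)(C)C)[C@@H](O[Si](C)(C)C(C)(C)C)/C(C)=C\C(C(=O)O)S(=O)(=O)c2ccccc2
F3 | step 12 | C9 enone | CC1(C)O[C@H]2O[C@@H](C(=O)/C(C)=C\CS(=O)(=O)c3ccccc3)[C@](O)(C(=C)COCc3ccc(OC)cc3)[C@H]2O1
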